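Tuesday's run carries 1.57 times Friday's catalyst but ends with 1.20 times its product, so I can't share your hunch of a fixed number of turnovers per catalyst: I count 80.0 on Friday and 60.9 on Tuesday at 30.0 min.

| setting | Friday's | Tuesday's | flask |
|---|---|---|---|
| left-handed substrate | 0.050 M | 0.050 M | 0.050 M |
| right-handed substrate | 0.050 M | 0.050 M | 0.050 M |
| partner | 3 equiv | 3 equiv | 3.00 equiv |
| free catalyst | 1.4 mol% | 2.2 mol% | 1 mol% |
| racemization catalyst | 0.1 mol% | 0.1 mol% | 0.1 mol% |
| remark | run made earlier | run made earlier |  |
| time |  |  | 30 min |

- Friday's (time / min: left-handed product / %, right-handed product / %): 5.00: 27, 7; 10.0: 31, 14; 15.0: 32, 15; 20.0: 35, 16; 25.0: 38, 16; 30.0: 40, 16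
- Tuesday's (time / min: left-handed product / %, right-handed product / %): 2.00: 17, 10; 6.00: 32, 14; 10.0: 38, 17; 15.0: 42, 20; 25.0: 47, 18; 30.0: 46, 21

(scatter of a reading: 1.5 percentage points)

1. left-handed product and right-handed product together, in percent of the left-handed substrate and right-handed substrate charged together, at 30 min
2. excess of left-handed product over right-handed product in the product at 30 min
3. whether the exchange between left-handed substrate and right-handed substrate keeps pace with the reaction: how far the product's excess at 30 min gets from its value without exchange to its value with instant exchange (above 80% keeps pace, below 20% hardly takes part, else lags behind)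

- free catalyst is single-handed; left-handed substrate and right-handed substrate are mirror images of each other, charged as a racemate, each of them at the stated concentration
- the earlier runs were read with a standard deviation of 1.5 percentage points
- an excess is the difference of the two amounts in percent of their sum
- an excess is below zero if the other one leads

A count that allows for thinning substrate takes the logarithm, as for a first-order loss. Friday's readings give 19.5 for what I call the turnover budget: the natural logarithm of substrate charged over substrate unreacted, divided by the fractional loading of free catalyst and by the equivalents of partner. Tuesday's readings give 16.8. Both runs hold partner at 3 equiv, so dividing by it is my assumption, not a reading. I keep Friday's budget, since its loading lies nearer the flask's, and for the flask I get 44.4%.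

The forecast says 46%, above my figure, with an excess of 47% and an exchange that lags behind; it holds that the way both runs start fast and then slow “points to a dying catalyst”.

The flask gives 46.0%, against my 44.4%, with an excess of 43.8%, and its exchange lags behind, getting 39% of the way.

racemization catalyst → spent catalyst B (k = 9.81 × 10⁻⁵ min⁻¹); left-handed substrate + racemization catalyst ⇌ right-handed substrate + racemization catalyst, rate k2*[racemization catalyst]*[left-handed substrate] forward; the back reaction follows from the equilibrium constant (k = 1740 M⁻¹ min⁻¹); partner → decomposed reagent (k = 0.0771 min⁻¹); partner + racemization catalyst → spent catalyst A (k = 1.07 M⁻¹ min⁻¹); partner + free catalyst + left-handed substrate → free catalyst + left-handed product (k = 1540 M⁻² min⁻¹); partner + free catalyst + right-handed substrate → free catalyst + right-handed product (k = 500 M⁻² min⁻¹) At 30.0 min the flask's [partner] stands at 3.91% of its charge and free catalyst at 100%. The neighbour holds 5.10 equiv of partner, everything else as in the flask, and the same budget gives it 63.1%; that neighbour gives 64.8%.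

The readings come from a simulation for an exercise; scatter was added.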